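Ring B is closed last across the unsubstituted C8–C9 bridge (eudesmane numbering; C1 carries the benzylic carbon C1′, C7 the hydroxyisopropyl group). The key step is a ring-closing metathesis between a vinyl group on the quaternary C10 of ring A and a vinyl group on C7 of an Evans-aldol chain attached through C6 to C5, followed in the same flask by hydrogenation of the resulting C8=C9 olefin, the only disubstituted one. It exploits that C8 and C9 are two bare methylenes between C7 and C10. The surviving tetrasubstituted C4=C5 olefin and the C6 oxygen are then transposed reductively into the C5=C6 alkene and the C4 stereocentre.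

Key step: step 11

Remark: ring carbons are numbered C1–C10 as in eudesmanes, C11 is the carbinol carbon and C1′ the benzylic carbon; the sense of induction of (S)-BINAP in step 1 is assumed to be the one known for cyclohex-2-enone.

Step 1
Reactants: 1 2-methylcyclohex-2-en-1-one; 2 trimethyl[(2-methylbut-3-yn-2-yl)oxy]silane
Product: 5 (2S,3R)-2-(1-hydroxyethyl)-2-methyl-3-[(1E)-3-methyl-3-(trimethylsilyloxy)but-1-en-1-yl]cyclohexan-1-one (both carbinol epimers), via alkenylzirconocene chloride 3 (not isolated), via zirconium enolate 4 (not isolated)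
Conditions: Cp2Zr(H)Cl, THF, rt; then 1, [Rh(cod)(MeCN)2]BF4 (5 mol %), (S)-BINAP (6 mol %), rt; then MeCHO, −78 → 0 °C; aq. NaHCO3
Reagents that add atoms: acetaldehyde, CC=O
Why: Hydrozirconation gives the (E)-alkenylzirconocene, the rhodium/(S)-BINAP-catalysed asymmetric conjugate addition (three-component conjugate addition–aldol reaction) sets C1 (R), and the zirconium enolate formed regiospecifically at C10 should add to acetaldehyde anti to the new C1 substituent, so that the C10 methyl ends cis to the C1 side chain; the carbinol centre is uncontrolled and is removed in step 2.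

Step 2
Reactants: 5 (2S,3R)-2-(1-hydroxyethyl)-2-methyl-3-[(1E)-3-methyl-3-(trimethylsilyloxy)but-1-en-1-yl]cyclohexan-1-one
Product: 6 (2R,3R)-2-ethenyl-2-methyl-3-[(1E)-3-methyl-3-(trimethylsilyloxy)but-1-en-1-yl]cyclohexan-1-one
Conditions: Burgess reagent (MeO2CN–SO2NEt3 inner salt), toluene, 70 °C
Reagents that add atoms: none
Why: Burgess dehydration (syn-elimination of the sulfamate ester) can only run toward the methyl group because C10 is quaternary, and its neutral conditions avoid retro-aldol cleavage; no stereocentre is formed.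

Step 3
Reactants: 6 (2R,3R)-2-ethenyl-2-methyl-3-[(1E)-3-methyl-3-(trimethylsilyloxy)but-1-en-1-yl]cyclohexan-1-one
Product: 8 (5R,6R)-6-ethenyl-2,6-dimethyl-5-[(1E)-3-methyl-3-(trimethylsilyloxy)but-1-en-1-yl]cyclohex-1-en-1-yl trifluoromethanesulfonate, via C4-methyl ketone 7 (not isolated)
Conditions: LDA, THF, −78 °C; MeI, −78 → −20 °C; then KHMDS, −78 °C; PhNTf2, −78 → 0 °C
Reagents that add atoms: iodomethane, CI; N-phenylbis(trifluoromethanesulfonimide), O=S(=O)(N(c1ccccc1)S(=O)(=O)C(F)(F)F)C(F)(F)F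
Why: C4 is the only enolisable position, so enolate methylation followed by a second deprotonation and O-triflation (enol triflate formation) should give the single tetrasubstituted C4=C5 enol triflate; the C4 centre of 7 is erased on purpose and is set in step 13.

Step 4
Reactants: 8 (5R,6R)-6-ethenyl-2,6-dimethyl-5-[(1E)-3-methyl-3-(trimethylsilyloxy)but-1-en-1-yl]cyclohex-1-en-1-yl trifluoromethanesulfonate; 9 1,3,5-trimethoxybenzene
Product: 10 (5R,6R)-6-ethenyl-2,6-dimethyl-5-[(1S)-3-methyl-1-(2,4,6-trimethoxyphenyl)but-2-en-1-yl]cyclohex-1-en-1-yl trifluoromethanesulfonate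
Conditions: Bi(OTf)3 (5 mol %), 9 (2.5 equiv), CH2Cl2, −30 → 0 °C
Reagents that add atoms: none
Why: Lewis-acid ionisation of the tertiary allylic silyl ether gives a dimethylallyl cation that undergoes Friedel–Crafts allylic alkylation of the arene at its less hindered secondary terminus C1′ (the adduct at the tertiary terminus is strained and reversible); with the C1–H bond eclipsing the allyl plane (allylic 1,3-strain) the arene should attack anti to the quaternary C10, which corresponds to the required (S) configuration at C1′.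

Step 5
Reactants: 10 (5R,6R)-6-ethenyl-2,6-dimethyl-5-[(1S)-3-methyl-1-(2,4,6-trimethoxyphenyl)but-2-en-1-yl]cyclohex-1-en-1-yl trifluoromethanesulfonate
Product: 11 (5R,6R)-6-ethenyl-2,6-dimethyl-5-[(1S)-3-methyl-1-(2,4,6-trimethoxyphenyl)butyl]cyclohex-1-en-1-yl trifluoromethanesulfonate
Conditions: Et3SiH, CF3CO2H, CH2Cl2, 0 °C
Reagents that add atoms: none
Why: Ionic hydrogenation (protonation to the tertiary carbocation, hydride transfer from the silane) should reduce only the trisubstituted olefin, because the vinyl group and the enol triflate cannot give comparably stabilised cations; no stereocentre is touched.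

Step 6
Reactants: 11 (5R,6R)-6-ethenyl-2,6-dimethyl-5-[(1S)-3-methyl-1-(2,4,6-trimethoxyphenyl)butyl]cyclohex-1-en-1-yl trifluoromethanesulfonate
Product: 12 (5R,6R)-6-ethenyl-2,6-dimethyl-5-[(1S)-3-methyl-1-(2,4,6-trimethoxyphenyl)butyl]cyclohex-1-ene-1-carbaldehyde
Conditions: Pd(PPh3)4 (5 mol %), CO (1 atm), Bu3SnH (slow addition), THF, 50 °C
Reagents that add atoms: carbon monoxide, [C-]#[O+]
Why: Palladium-catalysed reductive carbonylation (formylation) of the enol triflate by oxidative addition, CO insertion and hydride transfer from the stannane should give the tetrasubstituted enal (C6 introduced); the pendant vinyl group could only close a four-membered ring and stays untouched.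

Step 7
Reactants: 13 (4S)-4-benzyl-1,3-oxazolidin-2-one; 14 (2E)-but-2-enoyl chloride
Product: 15 (4S)-4-benzyl-3-[(2E)-but-2-enoyl]-1,3-oxazolidin-2-one
Conditions: n-BuLi, THF, −78 °C; then 14, −78 → 0 °C
Reagents that add atoms: none
Why: N-Acylation of the lithiated oxazolidinone with the acid chloride (Evans auxiliary acylation); the stereocentre of the auxiliary is untouched.

Step 8
Reactants: 12 (5R,6R)-6-ethenyl-2,6-dimethyl-5-[(1S)-3-methyl-1-(2,4,6-trimethoxyphenyl)butyl]cyclohex-1-ene-1-carbaldehyde; 15 (4S)-4-benzyl-3-[(2E)-but-2-enoyl]-1,3-oxazolidin-2-one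
Product: 16 (4S)-4-benzyl-3-[(2S)-2-[(S)-{(5R,6R)-6-ethenyl-2,6-dimethyl-5-[(1S)-3-methyl-1-(2,4,6-trimethoxyphenyl)butyl]cyclohex-1-en-1-yl}(hydroxy)methyl]but-3-enoyl]-1,3-oxazolidin-2-one
Conditions: 15, Bu2BOTf, Et3N, CH2Cl2, −78 → 0 °C; then 12, −78 → 0 °C; pH 7 buffer, MeOH
Reagents that add atoms: none
Why: Evans syn-aldol addition of the boron dienolate, which reacts at its α-carbon through a closed Zimmerman–Traxler transition state; the (S)-benzyl auxiliary should fix C7 (S, vinyl-bearing) and C6 (S) under reagent control, placing the C6 hydroxyl syn to the future C11 substituent.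

Step 9
Reactants: 16 (4S)-4-benzyl-3-[(2S)-2-[(S)-{(5R,6R)-6-ethenyl-2,6-dimethyl-5-[(1S)-3-methyl-1-(2,4,6-trimethoxyphenyl)butyl]cyclohex-1-en-1-yl}(hydroxy)methyl]but-3-enoyl]-1,3-oxazolidin-2-one
Product: 17 methyl (2S)-2-[(S)-{(5R,6R)-6-ethenyl-2,6-dimethyl-5-[(1S)-3-methyl-1-(2,4,6-trimethoxyphenyl)butyl]cyclohex-1-en-1-yl}(hydroxy)methyl]but-3-enoate
Conditions: Yb(OTf)3 (10 mol %), MeOH, 45 °C
Reagents that add atoms: methanol, CO
Why: Lewis-acid-catalysed methanolysis of the chelated N-acyloxazolidinone removes the auxiliary without base, so that neither retro-aldol cleavage nor conjugation of the β,γ-olefin (epimerisation at C7) should occur.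

Step 10
Reactants: 17 methyl (2S)-2-[(S)-{(5R,6R)-6-ethenyl-2,6-dimethyl-5-[(1S)-3-methyl-1-(2,4,6-trimethoxyphenyl)butyl]cyclohex-1-en-1-yl}(hydroxy)methyl]but-3-enoate
Product: 18 (1S,2S)-2-ethenyl-1-{(5R,6R)-6-ethenyl-2,6-dimethyl-5-[(1S)-3-methyl-1-(2,4,6-trimethoxyphenyl)butyl]cyclohex-1-en-1-yl}-3-methylbutane-1,3-diol
Conditions: MeLi, CeCl3, THF, −78 → −30 °C; aq. NH4Cl
Reagents that add atoms: methyllithium, [Li]C
Why: Double addition of the weakly basic methylcerium reagent to the ester (organocerium 1,2-addition) builds the C11 tertiary carbinol, while the low basicity and temperature should suppress enolisation at C7 and the anionic oxy-Cope rearrangement of the lithium alkoxide.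

Step 11
Reactants: 18 (1S,2S)-2-ethenyl-1-{(5R,6R)-6-ethenyl-2,6-dimethyl-5-[(1S)-3-methyl-1-(2,4,6-trimethoxyphenyl)butyl]cyclohex-1-en-1-yl}-3-methylbutane-1,3-diol
Product: 20 (1S,2S,4aR,5R)-2-(2-hydroxypropan-2-yl)-4a,8-dimethyl-5-[(1S)-3-methyl-1-(2,4,6-trimethoxyphenyl)butyl]-1,2,3,4,4a,5,6,7-octahydronaphthalen-1-ol, via hexahydronaphthalene diene 19 (not isolated)
Conditions: second-generation Grubbs catalyst (5 mol %), toluene, 80 °C; then H2 (5 bar), 70 °C, same flask
Reagents that add atoms: none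
Why: Ring-closing olefin metathesis: the ruthenium alkylidene loads on one vinyl group, forms the metallacyclobutane with the other and releases ethene, so that the C8=C9 double bond closes ring B, and under hydrogen the ruthenium residue becomes a hydride catalyst that saturates this olefin to the C8–C9 single bond. The closest known reaction type is the tandem ring-closing metathesis–hydrogenation of 1,7-dienes to cyclohexanes. Ring B (C5, C6, C7, C8, C9, C10) is closed as a six-membered carbocycle by metathesis of two terminal olefins, its other five ring bonds being already in place. No stereocentre is created: C1, C10 and C1′ come from steps 1 and 4 and C6 and C7 from step 8, and none of them can epimerise under these neutral conditions. The step needs chemoselectivity, which the substrate secures because the tetrasubstituted C4=C5 olefin is inert to both metathesis and the ruthenium hydride and because the side-chain olefin was saturated in step 5, so that only the two 1,7-related vinyl groups can react. The quaternary C10 and the substituents on C6 and C7 should favour the folded conformer that cyclises.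

Step 12
Reactants: 20 (1S,2S,4aR,5R)-2-(2-hydroxypropan-2-yl)-4a,8-dimethyl-5-[(1S)-3-methyl-1-(2,4,6-trimethoxyphenyl)butyl]-1,2,3,4,4a,5,6,7-octahydronaphthalen-1-ol
Product: 21 (1S,2S,4aR,5R)-2-(2-hydroxypropan-2-yl)-4a,8-dimethyl-5-[(1S)-3-methyl-1-(2,4,6-trimethoxyphenyl)butyl]-1,2,3,4,4a,5,6,7-octahydronaphthalen-1-yl formate
Conditions: HCO2H, DCC, DMAP (cat.), CH2Cl2, 0 °C
Reagents that add atoms: formic acid, O=CO
Why: Steglich esterification should acylate only the secondary allylic C6 hydroxyl (the tertiary C11 hydroxyl is too hindered), which installs leaving group and internal hydride source in one group; the configuration at C6 is retained.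

Step 13
Reactants: 21 (1S,2S,4aR,5R)-2-(2-hydroxypropan-2-yl)-4a,8-dimethyl-5-[(1S)-3-methyl-1-(2,4,6-trimethoxyphenyl)butyl]-1,2,3,4,4a,5,6,7-octahydronaphthalen-1-yl formate
Product: 22 2-[(2S,4aR,5R,8R)-4a,8-dimethyl-5-[(1S)-3-methyl-1-(2,4,6-trimethoxyphenyl)butyl]-2,3,4,4a,5,6,7,8-octahydronaphthalen-2-yl]propan-2-ol
Conditions: Pd(OAc)2 (5 mol %), PBu3 (20 mol %), dioxane, 100 °C
Reagents that add atoms: none
Why: Tsuji–Mandai palladium-catalysed hydrogenolysis of the allylic formate: ionisation anti to the C6 formate puts palladium on the face opposite to the C10 methyl, decarboxylation gives the palladium hydride, and hydride delivery from the metal face to the more substituted terminus C4 should move the olefin to C5=C6 and set C4 (R), its hydrogen trans and its methyl cis to the C10 methyl.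

Step 14
Reactants: 22 2-[(2S,4aR,5R,8R)-4a,8-dimethyl-5-[(1S)-3-methyl-1-(2,4,6-trimethoxyphenyl)butyl]-2,3,4,4a,5,6,7,8-octahydronaphthalen-2-yl]propan-2-ol
Product: 24 5-[(1S)-1-[(1R,4R,6S,8aR)-6-(2-hydroxypropan-2-yl)-4,8a-dimethyl-1,2,3,4,6,7,8,8a-octahydronaphthalen-1-yl]-3-methylbutyl]-2,4,6-trimethoxybenzene-1,3-dicarbaldehyde, via monoformyl lithium hemiaminal 23 (not isolated)
Conditions: n-BuLi, TMEDA, THF, 0 °C; DMF, −78 → 0 °C; then n-BuLi, 0 °C; DMF, −78 → 0 °C; aq. NH4Cl
Reagents that add atoms: N,N-dimethylformamide, CN(C)C=O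
Why: Directed ortho-lithiation between two methoxy groups and formylation with DMF; the lithium α-amino alkoxide formed first protects the first formyl group in the flask, so that a second lithiation–formylation should give the dialdehyde while the tertiary hydroxyl is carried as its alkoxide.

Step 15
Reactants: 24 5-[(1S)-1-[(1R,4R,6S,8aR)-6-(2-hydroxypropan-2-yl)-4,8a-dimethyl-1,2,3,4,6,7,8,8a-octahydronaphthalen-1-yl]-3-methylbutyl]-2,4,6-trimethoxybenzene-1,3-dicarbaldehyde
Product: 25 5-[(1S)-1-[(1R,4R,6S,8aR)-6-(2-hydroxypropan-2-yl)-4,8a-dimethyl-1,2,3,4,6,7,8,8a-octahydronaphthalen-1-yl]-3-methylbutyl]-2,4,6-trihydroxybenzene-1,3-dicarbaldehyde (target)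
Conditions: NaSEt, DMF, 120 °C; then dilute HCl to pH 4
Reagents that add atoms: none
Why: SN2 O-demethylation by ethanethiolate; all three methoxy groups are activated by ortho or para formyl groups, and the basic conditions should spare the tertiary alcohol, the C5=C6 olefin and all stereocentres.

Compound list
1 | 2-methylcyclohex-2-en-1-one | CC1=CCCCC1=O | starting material
2 | trimethyl[(2-methylbut-3-yn-2-yl)oxy]silane | C#CC(C)(C)O[Si](C)(C)C | starting material
3 | chlorido[(1E)-3-methyl-3-(trimethylsilyloxy)but-1-en-1-yl]zirconocene | C[Si](C)(C)OC(C)(C)/C=C/[Zr](Cl)(C1C=CC=C1)C1C=CC=C1 | intermediate (not isolated)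
4 | chloridozirconocene (3R)-2-methyl-3-[(1E)-3-methyl-3-(trimethylsilyloxy)but-1-en-1-yl]cyclohex-1-en-1-olate | CC1=C(O[Zr](Cl)(C2C=CC=C2)C2C=CC=C2)CCC[C@@H]1/C=C/C(C)(C)O[Si](C)(C)C | intermediate (not isolated)
5 | (2S,3R)-2-(1-hydroxyethyl)-2-methyl-3-[(1E)-3-methyl-3-(trimethylsilyloxy)but-1-en-1-yl]cyclohexan-1-one, both carbinol epimers | O=C1CCC[C@H](/C=C/C(C)(C)O[Si](C)(C)C)[C@@]1(C)C(C)O | intermediate
6 | (2R,3R)-2-ethenyl-2-methyl-3-[(1E)-3-methyl-3-(trimethylsilyloxy)but-1-en-1-yl]cyclohexan-1-one | O=C1CCC[C@H](/C=C/C(C)(C)O[Si](C)(C)C)[C@@]1(C)C=C | intermediate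
7 | (2R,3R)-2-ethenyl-2,6-dimethyl-3-[(1E)-3-methyl-3-(trimethylsilyloxy)but-1-en-1-yl]cyclohexan-1-one, both C6 epimers | O=C1C(C)CC[C@H](/C=C/C(C)(C)O[Si](C)(C)C)[C@@]1(C)C=C | intermediate (not isolated)
8 | (5R,6R)-6-ethenyl-2,6-dimethyl-5-[(1E)-3-methyl-3-(trimethylsilyloxy)but-1-en-1-yl]cyclohex-1-en-1-yl trifluoromethanesulfonate | FC(F)(F)S(=O)(=O)OC1=C(C)CC[C@H](/C=C/C(C)(C)O[Si](C)(C)C)[C@@]1(C)C=C | intermediate
9 | 1,3,5-trimethoxybenzene | COc1cc(OC)cc(OC)c1 | starting material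
10 | (5R,6R)-6-ethenyl-2,6-dimethyl-5-[(1S)-3-methyl-1-(2,4,6-trimethoxyphenyl)but-2-en-1-yl]cyclohex-1-en-1-yl trifluoromethanesulfonate | FC(F)(F)S(=O)(=O)OC1=C(C)CC[C@H]([C@H](C=C(C)C)c2c(OC)cc(OC)cc2OC)[C@@]1(C)C=C | intermediate
11 | (5R,6R)-6-ethenyl-2,6-dimethyl-5-[(1S)-3-methyl-1-(2,4,6-trimethoxyphenyl)butyl]cyclohex-1-en-1-yl trifluoromethanesulfonate | FC(F)(F)S(=O)(=O)OC1=C(C)CC[C@H]([C@H](CC(C)C)c2c(OC)cc(OC)cc2OC)[C@@]1(C)C=C | intermediate
12 | (5R,6R)-6-ethenyl-2,6-dimethyl-5-[(1S)-3-methyl-1-(2,4,6-trimethoxyphenyl)butyl]cyclohex-1-ene-1-carbaldehyde | O=CC1=C(C)CC[C@H]([C@H](CC(C)C)c2c(OC)cc(OC)cc2OC)[C@@]1(C)C=C | intermediate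
13 | (4S)-4-benzyl-1,3-oxazolidin-2-one | O=C1OC[C@H](Cc2ccccc2)N1 | starting material
14 | (2E)-but-2-enoyl chloride | C/C=C/C(Cl)=O | starting material
15 | (4S)-4-benzyl-3-[(2E)-but-2-enoyl]-1,3-oxazolidin-2-one | C/C=C/C(=O)N1[C@@H](Cc2ccccc2)COC1=O | intermediate
16 | (4S)-4-benzyl-3-[(2S)-2-[(S)-{(5R,6R)-6-ethenyl-2,6-dimethyl-5-[(1S)-3-methyl-1-(2,4,6-trimethoxyphenyl)butyl]cyclohex-1-en-1-yl}(hydroxy)methyl]but-3-enoyl]-1,3-oxazolidin-2-one | C=C[C@H](C(=O)N1[C@@H](Cc2ccccc2)COC1=O)[C@H](O)C1=C(C)CC[C@H]([C@H](CC(C)C)c2c(OC)cc(OC)cc2OC)[C@@]1(C)C=C | intermediate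
17 | methyl (2S)-2-[(S)-{(5R,6R)-6-ethenyl-2,6-dimethyl-5-[(1S)-3-methyl-1-(2,4,6-trimethoxyphenyl)butyl]cyclohex-1-en-1-yl}(hydroxy)methyl]but-3-enoate | C=C[C@H](C(=O)OC)[C@H](O)C1=C(C)CC[C@H]([C@H](CC(C)C)c2c(OC)cc(OC)cc2OC)[C@@]1(C)C=C | intermediate
18 | (1S,2S)-2-ethenyl-1-{(5R,6R)-6-ethenyl-2,6-dimethyl-5-[(1S)-3-methyl-1-(2,4,6-trimethoxyphenyl)butyl]cyclohex-1-en-1-yl}-3-methylbutane-1,3-diol | C=C[C@H](C(C)(C)O)[C@H](O)C1=C(C)CC[C@H]([C@H](CC(C)C)c2c(OC)cc(OC)cc2OC)[C@@]1(C)C=C | intermediate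
19 | (1S,2S,4aR,5R)-2-(2-hydroxypropan-2-yl)-4a,8-dimethyl-5-[(1S)-3-methyl-1-(2,4,6-trimethoxyphenyl)butyl]-1,2,4a,5,6,7-hexahydronaphthalen-1-ol | CC(C)C[C@H](c1c(OC)cc(OC)cc1OC)[C@H]1CCC(C)=C2[C@@H](O)[C@@H](C(C)(C)O)C=C[C@@]21C | intermediate (not isolated)
20 | (1S,2S,4aR,5R)-2-(2-hydroxypropan-2-yl)-4a,8-dimethyl-5-[(1S)-3-methyl-1-(2,4,6-trimethoxyphenyl)butyl]-1,2,3,4,4a,5,6,7-octahydronaphthalen-1-ol | CC(C)C[C@H](c1c(OC)cc(OC)cc1OC)[C@H]1CCC(C)=C2[C@@H](O)[C@@H](C(C)(C)O)CC[C@@]21C | intermediate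
21 | (1S,2S,4aR,5R)-2-(2-hydroxypropan-2-yl)-4a,8-dimethyl-5-[(1S)-3-methyl-1-(2,4,6-trimethoxyphenyl)butyl]-1,2,3,4,4a,5,6,7-octahydronaphthalen-1-yl formate | CC(C)C[C@H](c1c(OC)cc(OC)cc1OC)[C@H]1CCC(C)=C2[C@@H](OC=O)[C@@H](C(C)(C)O)CC[C@@]21C | intermediate
22 | 2-[(2S,4aR,5R,8R)-4a,8-dimethyl-5-[(1S)-3-methyl-1-(2,4,6-trimethoxyphenyl)butyl]-2,3,4,4a,5,6,7,8-octahydronaphthalen-2-yl]propan-2-ol | CC(C)C[C@H](c1c(OC)cc(OC)cc1OC)[C@H]1CC[C@@H](C)C2=C[C@@H](C(C)(C)O)CC[C@@]21C | intermediate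
23 | dilithium salt of the monoformyl N,N-dimethyl hemiaminal of 22 (aryl C3 carries CH(OLi)NMe2, C11 carries OLi; hemiaminal carbon unassigned) | CC(C)C[C@H](c1c(OC)cc(OC)c(C(O[Li])N(C)C)c1OC)[C@H]1CC[C@@H](C)C2=C[C@@H](C(C)(C)O[Li])CC[C@@]21C | intermediate (not isolated)
24 | 5-[(1S)-1-[(1R,4R,6S,8aR)-6-(2-hydroxypropan-2-yl)-4,8a-dimethyl-1,2,3,4,6,7,8,8a-octahydronaphthalen-1-yl]-3-methylbutyl]-2,4,6-trimethoxybenzene-1,3-dicarbaldehyde | CC(C)C[C@H](c1c(OC)c(C=O)c(OC)c(C=O)c1OC)[C@H]1CC[C@@H](C)C2=C[C@@H](C(C)(C)O)CC[C@@]21C | intermediate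
25 | 5-[(1S)-1-[(1R,4R,6S,8aR)-6-(2-hydroxypropan-2-yl)-4,8a-dimethyl-1,2,3,4,6,7,8,8a-octahydronaphthalen-1-yl]-3-methylbutyl]-2,4,6-trihydroxybenzene-1,3-dicarbaldehyde | CC(C)C[C@H](c1c(O)c(C=O)c(O)c(C=O)c1O)[C@H]1CC[C@@H](C)C2=C[C@@H](C(C)(C)O)CC[C@@]21C | target

Total step count: 15. Longest linear sequence: 14 steps (steps 1–6 and 8–15); step 7 is a one-step side branch.

Steps most likely to fail

Step 4. The arene may attack the allyl cation at its tertiary terminus or on the wrong face of C1′ (poor regio- and facial selectivity), or the cation may be lost by elimination. The fallback sets out from 6 and comes back at 10. The silyl ether is cleaved (K2CO3, MeOH) to the tertiary allylic alcohol F1, which is acetylated (Ac2O, DMAP, Et3N) to the tertiary allylic acetate F2. Lithium bis(2,4,6-trimethoxyphenyl)cuprate F3, made from 9 (n-BuLi, then CuI), displaces the acetate in an anti-SN2′ reaction at C1′ under irreversible, kinetically controlled conditions to give the aryl ketone F4. The conditions of step 3, passing through the C4-methyl ketone F5, then give 10.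

Step 13. Ionisation of the hindered C6 formate may be slow, and the π-allyl complex may lose a β-hydrogen or take the hydride at C6 (loss of regiocontrol). The fallback sets out from 20, skips step 12 and comes back at 22; it is a Myers reductive transposition. Mitsunobu displacement of the C6 hydroxyl with 2-nitrobenzenesulfonylhydrazide (PPh3, DEAD, THF, −30 °C) proceeds with inversion to the sulfonylhydrazine F6. On warming this loses the sulfinic acid to give the allylic diazene F7, whose retro-ene loss of dinitrogen delivers hydrogen to C4 on the same face as in step 13 and moves the olefin to C5=C6.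

Step 1. The α-methyl enone may turn over slowly or with low enantioselectivity in the rhodium-catalysed addition, and the zirconium enolate may be protonated instead of adding to acetaldehyde. The fallback sets out from 1 and 2 and comes back at 5. Hydroalumination of 2 (iBu2AlH, heptane, 50 °C) gives the alkenylalane F8, which is added to 1 under copper catalysis (Cu(OTf)2, chiral phosphoramidite ligand, Et2O, −30 °C) and trapped with Me3SiOTf as the silyl enol ether F9. Methyllithium (THF, 0 °C) then releases the lithium enolate F10, which undergoes the aldol addition to acetaldehyde at −78 °C.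

Further compounds
F1 | step 4 | (2R,3R)-2-ethenyl-3-[(1E)-3-hydroxy-3-methylbut-1-en-1-yl]-2-methylcyclohexan-1-one | O=C1CCC[C@H](/C=C/C(C)(C)O)[C@@]1(C)C=C
F2 | step 4 | (3E)-4-[(1R,2R)-2-ethenyl-2-methyl-3-oxocyclohexyl]-2-methylbut-3-en-2-yl acetate | O=C1CCC[C@H](/C=C/C(C)(C)OC(C)=O)[C@@]1(C)C=C
F3 | step 4 | lithium bis(2,4,6-trimethoxyphenyl)cuprate | [Li+].COc1cc(OC)cc(OC)c1[Cu-]c1c(OC)cc(OC)cc1OC
F4 | step 4 | (2R,3R)-2-ethenyl-2-methyl-3-[(1S)-3-methyl-1-(2,4,6-trimethoxyphenyl)but-2-en-1-yl]cyclohexan-1-one | O=C1CCC[C@H]([C@H](C=C(C)C)c2c(OC)cc(OC)cc2OC)[C@@]1(C)C=C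
F5 | step 4 | (2R,3R)-2-ethenyl-2,6-dimethyl-3-[(1S)-3-methyl-1-(2,4,6-trimethoxyphenyl)but-2-en-1-yl]cyclohexan-1-one, both C6 epimers | O=C1C(C)CC[C@H]([C@H](C=C(C)C)c2c(OC)cc(OC)cc2OC)[C@@]1(C)C=C
F6 | step 13 | N-[(1R,2S,4aR,5R)-2-(2-hydroxypropan-2-yl)-4a,8-dimethyl-5-[(1S)-3-methyl-1-(2,4,6-trimethoxyphenyl)butyl]-1,2,3,4,4a,5,6,7-octahydronaphthalen-1-yl]-2-nitrobenzenesulfonohydrazide | CC(C)C[C@H](c1c(OC)cc(OC)cc1OC)[C@H]1CCC(C)=C2[C@H](N(N)S(=O)(=O)c3ccccc3[N+](=O)[O-])[C@@H](C(C)(C)O)CC[C@@]21C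
F7 | step 13 | 2-[(1R,2S,4aR,5R)-1-diazenyl-4a,8-dimethyl-5-[(1S)-3-methyl-1-(2,4,6-trimethoxyphenyl)butyl]-1,2,3,4,4a,5,6,7-octahydronaphthalen-2-yl]propan-2-ol | CC(C)C[C@H](c1c(OC)cc(OC)cc1OC)[C@H]1CCC(C)=C2[C@H](N=N)[C@@H](C(C)(C)O)CC[C@@]21C
F8 | step 1 | bis(2-methylpropyl)[(1E)-3-methyl-3-(trimethylsilyloxy)but-1-en-1-yl]alumane | CC(C)C[Al](CC(C)C)/C=C/C(C)(C)O[Si](C)(C)C
F9 | step 1 | trimethyl{[(3R)-2-methyl-3-[(1E)-3-methyl-3-(trimethylsilyloxy)but-1-en-1-yl]cyclohex-1-en-1-yl]oxy}silane | CC1=C(O[Si](C)(C)C)CCC[C@@H]1/C=C/C(C)(C)O[Si](C)(C)C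
F10 | step 1 | lithium (3R)-2-methyl-3-[(1E)-3-methyl-3-(trimethylsilyloxy)but-1-en-1-yl]cyclohex-1-en-1-olate | CC1=C(O[Li])CCC[C@@H]1/C=C/C(C)(C)O[Si](C)(C)C
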